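## Retrosynthetic overview

- The oxirane is made last, by Shi epoxidation of a prenyl α-hydroxy ketone. That ketone comes from a 2,3-diol by oxidation, and the diol from isobutenyl-copper opening of an erythro 2,2-disubstituted epoxy alcohol.
- The epoxy alcohol comes from hydroxyl-directed epoxidation of a lipase-resolved (2S)-3-cyclohexylbut-3-en-2-ol. Its methyl carbinol centre relays to the quaternary carbinol and is then oxidised away.
- The allylic alcohol comes from an enone, made by Stille coupling of a 2-iodoalkene. That traces back through alkyne and aldehyde to (1S,3S,4S)-3-bromo-4-chloro-4-methylcyclohexanecarbonitrile.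
- The bromochloride comes from a tertiary alcohol via a bromonium ion (Cl enters anti to Br). The bromide comes from bromide opening of the cyclic sulfate of a trans-diol (inversion at C3), and the diol from stereoconvergent hydrolysis of the epoxides of a Diels–Alder adduct.
- Ring order: the cyclohexane first (catalytic asymmetric Diels–Alder of isoprene with 2,2,2-trifluoroethyl acrylate sets C1), the oxirane last.

Assumption: the SMILES is read as (3S)-carbinol, (2R)-oxirane and a (1S,3S,4S)-ring in which Br is cis to the side chain and trans to Cl (all three equatorial, methyl axial).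

## Route

Step 1
Reactants: 1 isoprene (2-methylbuta-1,3-diene); 2 2,2,2-trifluoroethyl acrylate
Product: 3 2,2,2-trifluoroethyl (1S)-4-methylcyclohex-3-ene-1-carboxylate
Conditions: (R)-1-(2-methylphenyl)-3,3-diphenyltetrahydro-1H,3H-pyrrolo[1,2-c][1,3,2]oxazaborole protonated by Tf2NH (10 mol %), CH2Cl2, −78 → −20 °C
Reagents that add atoms: none
Why: Catalytic enantioselective Diels–Alder reaction in which the protonated oxazaborolidine binds the acrylate and shields one face, so isoprene adds with para regiochemistry and sets the (S)-configured C1 as the first stereocentre (same sense as the analogous butadiene adduct; the antipodal catalyst is equally available).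

Step 2
Reactants: 3 2,2,2-trifluoroethyl (1S)-4-methylcyclohex-3-ene-1-carboxylate
Product: 4 2,2,2-trifluoroethyl (3S)-6-methyl-7-oxabicyclo[4.1.0]heptane-3-carboxylate (both cis-fused epoxide diastereomers, ca. 1:1)
Conditions: mCPBA (1.1 equiv), CH2Cl2, 0 °C
Reagents that add atoms: 3-chloroperoxybenzoic acid (mCPBA), OOC(=O)c1cccc(Cl)c1
Why: Prilezhaev epoxidation of the only alkene, where no facial selectivity is needed because both epoxides converge in step 3.

Step 3
Reactants: 4 2,2,2-trifluoroethyl (3S)-6-methyl-7-oxabicyclo[4.1.0]heptane-3-carboxylate (epoxide mixture)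
Product: 5 2,2,2-trifluoroethyl (1S,3R,4R)-3,4-dihydroxy-4-methylcyclohexane-1-carboxylate
Conditions: HClO4 (0.1 M aq., cat.), THF/H2O 3:1, 0 → 23 °C
Reagents that add atoms: water, O
Why: Acid-catalysed epoxide hydrolysis under Fürst–Plattner (trans-diaxial) control is stereoconvergent, since the epoxide trans to the ester opens at C4 and the cis epoxide at C3, so both give the diol with C3–OH trans and C4–OH cis to the ester, as is known for the two limonene oxides.

Step 4
Reactants: 5 2,2,2-trifluoroethyl (1S,3R,4R)-3,4-dihydroxy-4-methylcyclohexane-1-carboxylate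
Product: 6 (1S,3R,4R)-3,4-dihydroxy-4-methylcyclohexane-1-carboxamide
Conditions: NH3 (7 M in MeOH), 23 °C
Reagents that add atoms: ammonia, N
Why: Aminolysis of the activated trifluoroethyl ester gives the primary amide without touching a stereocentre, and any hydroxy lactone formed in step 3 is opened to the same amide.

Step 5
Reactants: 6 (1S,3R,4R)-3,4-dihydroxy-4-methylcyclohexane-1-carboxamide
Product: 8 (1S,3R,4R)-3,4-dihydroxy-4-methylcyclohexane-1-carbonitrile, via secondary trifluoroacetate 7 (not isolated)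
Conditions: (CF3CO)2O, pyridine, CH2Cl2, 0 °C; then K2CO3 (cat.), MeOH, 0 °C
Reagents that add atoms: none
Why: Dehydration of the primary amide with trifluoroacetic anhydride gives the nitrile and mild methanolysis removes the trifluoroacetate formed on the secondary alcohol, leaving a small linear cyano group that lets the ring flip in steps 6 to 8.

Step 6
Reactants: 8 (1S,3R,4R)-3,4-dihydroxy-4-methylcyclohexane-1-carbonitrile
Product: 10 (3aR,5S,7aR)-7a-methyl-2,2-dioxohexahydro-1,3,2-benzodioxathiole-5-carbonitrile (cyclic sulfate of 8), via cyclic sulfite 9 (not isolated)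
Conditions: SOCl2, Et3N, CH2Cl2, 0 °C; then RuCl3·3H2O (1 mol %), NaIO4, MeCN/H2O, 0 °C
Reagents that add atoms: thionyl chloride, O=S(Cl)Cl; sodium periodate, [Na+].[O-]I(=O)(=O)=O
Why: Sharpless cyclic sulfate synthesis (cyclic sulfite, then RuO4-catalysed oxidation), possible because with only a cyano group at C1 the trans-diol reaches the diequatorial chair, and it activates C3–O while masking the tertiary oxygen without changing a stereocentre.

Step 7
Reactants: 10 (3aR,5S,7aR)-7a-methyl-2,2-dioxohexahydro-1,3,2-benzodioxathiole-5-carbonitrile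
Product: 12 (1S,3S,4R)-3-bromo-4-hydroxy-4-methylcyclohexane-1-carbonitrile, via lithium alkyl sulfate 11 (not isolated)
Conditions: LiBr, THF, 23 → 45 °C; then H2SO4 (cat.), H2O (2 equiv), THF, 23 °C
Reagents that add atoms: lithium bromide, [Li+].[Br-]
Why: SN2 opening of the cyclic sulfate by bromide occurs at the secondary carbon C3 with inversion, which places Br cis to the cyano group (3S), and acid hydrolysis of the tertiary sulfate monoester then frees the alcohol (either C4 epimer would serve in step 8).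

Step 8
Reactants: 12 (1S,3S,4R)-3-bromo-4-hydroxy-4-methylcyclohexane-1-carbonitrile
Product: 13 (1S,3S,4S)-3-bromo-4-chloro-4-methylcyclohexane-1-carbonitrile
Conditions: HCl (g), CH2Cl2, −20 → 0 °C
Reagents that add atoms: hydrogen chloride, Cl
Why: SN1 ionisation of the tertiary alcohol gives a cation bridged by the neighbouring bromine (bromonium ion, Winstein-type neighbouring-group participation) on the face fixed in step 7, and chloride opens it at the tertiary carbon anti to Br (Markovnikov), setting (4S) with Cl trans to Br, the small cyano group allowing the ring flip that this trans-diaxial opening needs.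

Step 9
Reactants: 13 (1S,3S,4S)-3-bromo-4-chloro-4-methylcyclohexane-1-carbonitrile
Product: 15 (1S,3S,4S)-3-bromo-4-chloro-4-methylcyclohexane-1-carbaldehyde, via N-aluminoimine 14 (not isolated)
Conditions: i-Bu2AlH (1.2 equiv), toluene, −78 °C; then 1 M HCl (aq), 0 °C
Reagents that add atoms: water, O
Why: Partial reduction of the nitrile by i-Bu2AlH stops at the N-aluminoimine at −78 °C, which is hydrolysed to the aldehyde on work-up, while alkyl chlorides and bromides are not reduced under these conditions.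

Step 10
Reactants: 15 (1S,3S,4S)-3-bromo-4-chloro-4-methylcyclohexane-1-carbaldehyde; 16 dimethyl (1-diazo-2-oxopropyl)phosphonate
Product: 17 (1S,2S,4S)-2-bromo-1-chloro-4-ethynyl-1-methylcyclohexane
Conditions: K2CO3, MeOH, 0 → 23 °C
Reagents that add atoms: none
Why: Seyferth–Gilbert homologation in the Ohira–Bestmann variant converts the aldehyde into the terminal alkyne under mild carbonate/methanol conditions that leave the halides and the C1 centre untouched.

Step 11
Reactants: 17 (1S,2S,4S)-2-bromo-1-chloro-4-ethynyl-1-methylcyclohexane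
Product: 18 (1S,2S,4S)-2-bromo-1-chloro-4-(1-iodoethenyl)-1-methylcyclohexane
Conditions: NaI, Me3SiCl, H2O (0.5 equiv), MeCN, 0 → 23 °C
Reagents that add atoms: sodium iodide, [Na+].[I-]
Why: Markovnikov hydroiodination of the terminal alkyne by HI made in the flask gives the 2-iodo-1-alkene, the handle for attaching the acetyl carbons at the internal alkyne carbon.

Step 12
Reactants: 18 (1S,2S,4S)-2-bromo-1-chloro-4-(1-iodoethenyl)-1-methylcyclohexane; 19 tributyl(1-ethoxyethenyl)stannane
Product: 21 3-[(1S,3S,4S)-3-bromo-4-chloro-4-methylcyclohexyl]but-3-en-2-one, via dienyl ethyl ether 20 (not isolated)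
Conditions: Pd2(dba)3 (2.5 mol %), AsPh3 (20 mol %), CuI (10 mol %), NMP, 40 °C; then 1 M HCl (aq), THF, 0 °C
Reagents that add atoms: water, O
Why: Stille cross-coupling of the vinyl iodide with the 1-ethoxyvinylstannane (an acetyl anion equivalent; zerovalent palladium does not insert into the unactivated alkyl halides here) followed by enol ether hydrolysis gives the α-methylene methyl ketone.

Step 13
Reactants: 21 3-[(1S,3S,4S)-3-bromo-4-chloro-4-methylcyclohexyl]but-3-en-2-one
Product: 22 (2RS)-3-[(1S,3S,4S)-3-bromo-4-chloro-4-methylcyclohexyl]but-3-en-2-ol (1:1 carbinol epimers)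
Conditions: NaBH4, CeCl3·7H2O, MeOH, −78 °C
Reagents that add atoms: none
Why: Luche 1,2-reduction of the enone gives the allylic alcohol as both carbinol epimers, the substrate for the enzymatic resolution.

Step 14
Reactants: 22 (2RS)-3-[(1S,3S,4S)-3-bromo-4-chloro-4-methylcyclohexyl]but-3-en-2-ol
Product: 23 (2S)-3-[(1S,3S,4S)-3-bromo-4-chloro-4-methylcyclohexyl]but-3-en-2-ol
Conditions: immobilised Candida antarctica lipase B, vinyl acetate, t-BuOMe, 30 °C, to ca. 52 % conversion
Reagents that add atoms: none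
Why: Lipase-catalysed kinetic resolution by transesterification (Kazlauskas rule) acylates only the (2R)-carbinol epimer, so the (2S)-alcohol, whose centre will direct the quaternary carbinol, is recovered unchanged and separated from the acetate.

Step 15
Reactants: 23 (2S)-3-[(1S,3S,4S)-3-bromo-4-chloro-4-methylcyclohexyl]but-3-en-2-ol
Product: 24 (1S)-1-{(2R)-2-[(1S,3S,4S)-3-bromo-4-chloro-4-methylcyclohexyl]oxiran-2-yl}ethan-1-ol
Conditions: VO(acac)2 (3 mol %), t-BuOOH (in decane), CH2Cl2, 0 → 23 °C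
Reagents that add atoms: tert-butyl hydroperoxide, CC(C)(C)OO
Why: Hydroxyl-directed epoxidation in which the vanadate-ester transition state avoids allylic 1,2-strain between the ring substituent on the alkene and the carbinol methyl, giving the erythro epoxy alcohol and so setting the quaternary centre ((2R)-oxirane from the (1S)-carbinol).

Step 16
Reactants: 24 (1S)-1-{(2R)-2-[(1S,3S,4S)-3-bromo-4-chloro-4-methylcyclohexyl]oxiran-2-yl}ethan-1-ol; 25 (2-methylprop-1-en-1-yl)magnesium bromide
Product: 26 (2S,3S)-3-[(1S,3S,4S)-3-bromo-4-chloro-4-methylcyclohexyl]-6-methylhept-5-ene-2,3-diol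
Conditions: 25 (3 equiv), CuI (15 mol %), THF, −40 → −15 °C; then aq. NH4Cl
Reagents that add atoms: none
Why: Copper-catalysed SN2 opening of the 2,2-disubstituted epoxide by the alkenyl Grignard reagent occurs at the unhindered CH2 terminus, installing the prenyl group and leaving the quaternary C–O centre untouched (its descriptor becomes 3S only through the change in CIP priorities).

Step 17
Reactants: 26 (2S,3S)-3-[(1S,3S,4S)-3-bromo-4-chloro-4-methylcyclohexyl]-6-methylhept-5-ene-2,3-diol
Product: 27 (3S)-3-[(1S,3S,4S)-3-bromo-4-chloro-4-methylcyclohexyl]-3-hydroxy-6-methylhept-5-en-2-one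
Conditions: IBX, DMSO, 23 °C
Reagents that add atoms: none
Why: IBX oxidises the secondary alcohol of the 1,2-diol to the ketone without glycol cleavage and cannot oxidise the tertiary alcohol, which removes the relay centre and prevents 5-exo attack of that hydroxyl on the epoxide made next.

Step 18
Reactants: 27 (3S)-3-[(1S,3S,4S)-3-bromo-4-chloro-4-methylcyclohexyl]-3-hydroxy-6-methylhept-5-en-2-one
Product: 28 (3S)-3-[(1S,3S,4S)-3-bromo-4-chloro-4-methylcyclohexyl]-4-[(2R)-3,3-dimethyloxiran-2-yl]-3-hydroxybutan-2-one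
Conditions: 1,2:4,5-di-O-isopropylidene-β-D-erythro-2,3-hexodiulo-2,6-pyranose (D-fructose-derived Shi ketone, 30 mol %), Oxone (2KHSO5·KHSO4·K2SO4), K2CO3, Bu4NHSO4, MeCN/CH2(OMe)2/aq. buffer pH 10.5, 0 °C
Reagents that add atoms: potassium peroxymonosulfate, [K+].[O-]S(=O)(=O)OO
Why: Shi asymmetric epoxidation, in which the dioxirane of the D-fructose-derived ketone epoxidises the trisubstituted prenyl alkene through the spiro transition state under reagent control to give the (2R)-oxirane, while the buffered basic medium preserves the acid-sensitive epoxy alcohol.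

## Compound list

1 | isoprene | CC(=C)C=C | starting material
2 | 2,2,2-trifluoroethyl acrylate | C=CC(=O)OCC(F)(F)F | starting material
3 | 2,2,2-trifluoroethyl (1S)-4-methylcyclohex-3-ene-1-carboxylate | O=C(OCC(F)(F)F)[C@H]1CCC(C)=CC1 | intermediate
4 | 2,2,2-trifluoroethyl (3S)-6-methyl-7-oxabicyclo[4.1.0]heptane-3-carboxylate (two epoxide diastereomers) | O=C(OCC(F)(F)F)[C@H]1CCC2(C)OC2C1 | intermediate
5 | 2,2,2-trifluoroethyl (1S,3R,4R)-3,4-dihydroxy-4-methylcyclohexane-1-carboxylate | O=C(OCC(F)(F)F)[C@H]1CC[C@@](C)(O)[C@H](O)C1 | intermediate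
6 | (1S,3R,4R)-3,4-dihydroxy-4-methylcyclohexane-1-carboxamide | NC(=O)[C@H]1CC[C@@](C)(O)[C@H](O)C1 | intermediate
7 | (1R,2R,5S)-5-cyano-2-hydroxy-2-methylcyclohexyl trifluoroacetate | N#C[C@H]1CC[C@@](C)(O)[C@H](OC(=O)C(F)(F)F)C1 | intermediate
8 | (1S,3R,4R)-3,4-dihydroxy-4-methylcyclohexane-1-carbonitrile | N#C[C@H]1CC[C@@](C)(O)[C@H](O)C1 | intermediate
9 | (3aR,5S,7aR)-7a-methyl-2-oxohexahydro-1,3,2-benzodioxathiole-5-carbonitrile (cyclic sulfite, both S-epimers) | N#C[C@H]1CC[C@@]2(C)OS(=O)O[C@@H]2C1 | intermediate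
10 | (3aR,5S,7aR)-7a-methyl-2,2-dioxohexahydro-1,3,2-benzodioxathiole-5-carbonitrile (cyclic sulfate) | N#C[C@H]1CC[C@@]2(C)OS(=O)(=O)O[C@@H]2C1 | intermediate
11 | lithium (1R,2S,4S)-2-bromo-4-cyano-1-methylcyclohexyl sulfate | N#C[C@H]1CC[C@@](C)(OS(=O)(=O)[O-])[C@@H](Br)C1.[Li+] | intermediate
12 | (1S,3S,4R)-3-bromo-4-hydroxy-4-methylcyclohexane-1-carbonitrile | N#C[C@H]1CC[C@@](C)(O)[C@@H](Br)C1 | intermediate
13 | (1S,3S,4S)-3-bromo-4-chloro-4-methylcyclohexane-1-carbonitrile | N#C[C@H]1CC[C@](C)(Cl)[C@@H](Br)C1 | intermediate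
14 | N-(diisobutylalumanyl)imine of aldehyde 15 | CC(C)C[Al](CC(C)C)N=C[C@H]1CC[C@](C)(Cl)[C@@H](Br)C1 | intermediate
15 | (1S,3S,4S)-3-bromo-4-chloro-4-methylcyclohexane-1-carbaldehyde | O=C[C@H]1CC[C@](C)(Cl)[C@@H](Br)C1 | intermediate
16 | dimethyl (1-diazo-2-oxopropyl)phosphonate | CC(=O)C(=[N+]=[N-])P(=O)(OC)OC | starting material
17 | (1S,2S,4S)-2-bromo-1-chloro-4-ethynyl-1-methylcyclohexane | C#C[C@H]1CC[C@](C)(Cl)[C@@H](Br)C1 | intermediate
18 | (1S,2S,4S)-2-bromo-1-chloro-4-(1-iodoethenyl)-1-methylcyclohexane | C=C(I)[C@H]1CC[C@](C)(Cl)[C@@H](Br)C1 | intermediate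
19 | tributyl(1-ethoxyethenyl)stannane | CCCC[Sn](CCCC)(CCCC)C(=C)OCC | starting material
20 | (1S,2S,4S)-2-bromo-1-chloro-4-(3-ethoxybuta-1,3-dien-2-yl)-1-methylcyclohexane | CCOC(=C)C(=C)[C@H]1CC[C@](C)(Cl)[C@@H](Br)C1 | intermediate
21 | 3-[(1S,3S,4S)-3-bromo-4-chloro-4-methylcyclohexyl]but-3-en-2-one | CC(=O)C(=C)[C@H]1CC[C@](C)(Cl)[C@@H](Br)C1 | intermediate
22 | (2RS)-3-[(1S,3S,4S)-3-bromo-4-chloro-4-methylcyclohexyl]but-3-en-2-ol | CC(O)C(=C)[C@H]1CC[C@](C)(Cl)[C@@H](Br)C1 | intermediate
23 | (2S)-3-[(1S,3S,4S)-3-bromo-4-chloro-4-methylcyclohexyl]but-3-en-2-ol | C[C@H](O)C(=C)[C@H]1CC[C@](C)(Cl)[C@@H](Br)C1 | intermediate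
24 | (1S)-1-{(2R)-2-[(1S,3S,4S)-3-bromo-4-chloro-4-methylcyclohexyl]oxiran-2-yl}ethan-1-ol | C[C@H](O)[C@]1(CO1)[C@H]1CC[C@](C)(Cl)[C@@H](Br)C1 | intermediate
25 | (2-methylprop-1-en-1-yl)magnesium bromide | CC(C)=C[Mg]Br | starting material
26 | (2S,3S)-3-[(1S,3S,4S)-3-bromo-4-chloro-4-methylcyclohexyl]-6-methylhept-5-ene-2,3-diol | C[C@H](O)[C@](O)(CC=C(C)C)[C@H]1CC[C@](C)(Cl)[C@@H](Br)C1 | intermediate
27 | (3S)-3-[(1S,3S,4S)-3-bromo-4-chloro-4-methylcyclohexyl]-3-hydroxy-6-methylhept-5-en-2-one | CC(=O)[C@](O)(CC=C(C)C)[C@H]1CC[C@](C)(Cl)[C@@H](Br)C1 | intermediate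
28 | (3S)-3-[(1S,3S,4S)-3-bromo-4-chloro-4-methylcyclohexyl]-4-[(2R)-3,3-dimethyloxiran-2-yl]-3-hydroxybutan-2-one | CC(=O)[C@](O)(C[C@H]1OC1(C)C)[C@H]1CC[C@](C)(Cl)[C@@H](Br)C1 | target

## Step count and risks

Total steps: 18. Longest linear sequence: 18 steps (from 1 and 2 to 28).

Steps most likely to fail:

Step 8 (tertiary alcohol to chloride through the bromonium ion). The chloride may open the bridged ion at C3 instead, or bromine may be lost to give the alkene, which would then re-add from the other face. The fallback gives up the stepwise sequence for a direct anti addition and sets out from 3. Ammonolysis (NH3, MeOH) gives (1S)-4-methylcyclohex-3-ene-1-carboxamide F1. Dehydration with (CF3CO)2O and pyridine gives (1S)-4-methylcyclohex-3-ene-1-carbonitrile F2. N-Bromosuccinimide with Et4NCl (CH2Cl2/MeCN, −40 °C, Markovnikov anti addition of BrCl) then gives 13 as the minor adduct. The major adduct is the trans-diaxial diastereomer (1S,3R,4R)-3-bromo-4-chloro-4-methylcyclohexane-1-carbonitrile F3 (expected about 3:1 over 13), which is removed by chromatography. The route is rejoined at 13.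

Step 16 (Grignard/copper epoxide opening in the presence of the secondary bromide and tertiary chloride, with possible Payne rearrangement of the magnesium alkoxide). The fallback builds the quaternary centre by chelation-controlled allylation instead and sets out from 22, using the other carbinol epimer.
- The lipase acylation of step 14 delivers (2R)-3-[(1S,3S,4S)-3-bromo-4-chloro-4-methylcyclohexyl]but-3-en-2-yl acetate F4, and methanolysis (K2CO3, MeOH) gives the (2R)-alcohol (2R)-3-[(1S,3S,4S)-3-bromo-4-chloro-4-methylcyclohexyl]but-3-en-2-ol F5.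
- 4-Methoxybenzyl trichloroacetimidate with catalytic PPTS gives the ether (2R)-3-[(1S,3S,4S)-3-bromo-4-chloro-4-methylcyclohexyl]but-3-en-2-yl 4-methoxybenzyl ether F6.
- OsO4 (cat.)/NaIO4/2,6-lutidine cleaves the methylene group to the ketone (2R)-1-[(1S,3S,4S)-3-bromo-4-chloro-4-methylcyclohexyl]-2-[(4-methoxybenzyl)oxy]propan-1-one F7.
- Allyltributylstannane with MgBr2·OEt2 (CH2Cl2, −78 → −20 °C) adds through the Cram chelate anti to the methyl group and gives (2R,3S)-3-[(1S,3S,4S)-3-bromo-4-chloro-4-methylcyclohexyl]-2-[(4-methoxybenzyl)oxy]hex-5-en-3-ol F8.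
- Cross-metathesis with 2-methyl-2-butene (second-generation Grubbs catalyst, 40 °C) gives (2R,3S)-3-[(1S,3S,4S)-3-bromo-4-chloro-4-methylcyclohexyl]-2-[(4-methoxybenzyl)oxy]-6-methylhept-5-en-3-ol F9.
- DDQ (CH2Cl2/pH 7 buffer) frees the diol (2R,3S)-3-[(1S,3S,4S)-3-bromo-4-chloro-4-methylcyclohexyl]-6-methylhept-5-ene-2,3-diol F10, the C2 epimer of 26.
- IBX oxidation of F10 rejoins the route at 27.

Step 11 (HI and iodide in the presence of the vicinal bromochloride and the tertiary chloride). The fallback avoids acid and free iodide and sets out from 17. Ruthenium-catalysed Markovnikov hydrosilylation (Et3SiH, [Cp*Ru(MeCN)3]PF6, CH2Cl2, 0 → 23 °C) gives the 1,1-disubstituted vinylsilane triethyl{1-[(1S,3S,4S)-3-bromo-4-chloro-4-methylcyclohexyl]ethenyl}silane F11. Ipso-iododesilylation with N-iodosuccinimide in (CF3)2CHOH at 0 °C then rejoins the route at 18.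

Further compounds
F1 | step 8 | (1S)-4-methylcyclohex-3-ene-1-carboxamide | NC(=O)[C@H]1CCC(C)=CC1
F2 | step 8 | (1S)-4-methylcyclohex-3-ene-1-carbonitrile | N#C[C@H]1CCC(C)=CC1
F3 | step 8 | (1S,3R,4R)-3-bromo-4-chloro-4-methylcyclohexane-1-carbonitrile | N#C[C@H]1CC[C@@](C)(Cl)[C@H](Br)C1
F4 | step 16 | (2R)-3-[(1S,3S,4S)-3-bromo-4-chloro-4-methylcyclohexyl]but-3-en-2-yl acetate | C[C@@H](OC(C)=O)C(=C)[C@H]1CC[C@](C)(Cl)[C@@H](Br)C1
F5 | step 16 | (2R)-3-[(1S,3S,4S)-3-bromo-4-chloro-4-methylcyclohexyl]but-3-en-2-ol | C[C@@H](O)C(=C)[C@H]1CC[C@](C)(Cl)[C@@H](Br)C1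
F6 | step 16 | (2R)-3-[(1S,3S,4S)-3-bromo-4-chloro-4-methylcyclohexyl]but-3-en-2-yl 4-methoxybenzyl ether | C[C@@H](OCc1ccc(OC)cc1)C(=C)[C@H]1CC[C@](C)(Cl)[C@@H](Br)C1
F7 | step 16 | (2R)-1-[(1S,3S,4S)-3-bromo-4-chloro-4-methylcyclohexyl]-2-[(4-methoxybenzyl)oxy]propan-1-one | C[C@@H](OCc1ccc(OC)cc1)C(=O)[C@H]1CC[C@](C)(Cl)[C@@H](Br)C1
F8 | step 16 | (2R,3S)-3-[(1S,3S,4S)-3-bromo-4-chloro-4-methylcyclohexyl]-2-[(4-methoxybenzyl)oxy]hex-5-en-3-ol | C[C@@H](OCc1ccc(OC)cc1)[C@](O)(CC=C)[C@H]1CC[C@](C)(Cl)[C@@H](Br)C1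
F9 | step 16 | (2R,3S)-3-[(1S,3S,4S)-3-bromo-4-chloro-4-methylcyclohexyl]-2-[(4-methoxybenzyl)oxy]-6-methylhept-5-en-3-ol | C[C@@H](OCc1ccc(OC)cc1)[C@](O)(CC=C(C)C)[C@H]1CC[C@](C)(Cl)[C@@H](Br)C1
F10 | step 16 | (2R,3S)-3-[(1S,3S,4S)-3-bromo-4-chloro-4-methylcyclohexyl]-6-methylhept-5-ene-2,3-diol | C[C@@H](O)[C@](O)(CC=C(C)C)[C@H]1CC[C@](C)(Cl)[C@@H](Br)C1
F11 | step 11 | triethyl{1-[(1S,3S,4S)-3-bromo-4-chloro-4-methylcyclohexyl]ethenyl}silane | CC[Si](CC)(CC)C(=C)[C@H]1CC[C@](C)(Cl)[C@@H](Br)C1
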